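**Retrosynthetic overview**
1. The target is the 6-angelate of 6α-hydroxysclareol; the last disconnection is the C6–O acyl bond (triol + angelic acid), since only the secondary 6α-OH can be acylated.
2. The 8α-OH/C7H2 unit of the triol comes from hydride opening of a 7α,8α-epoxide, made by hydroxyl-directed epoxidation of a Δ7 6α-allylic alcohol.
3. Key disconnection: the C6–O bond, formed by a suprafacial [3,3]-sigmatropic 1,3-transposition (allyl perrhenate) of a Δ6 8α-tertiary allylic alcohol, which transfers the 8α configuration to C6.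
4. That allylic alcohol comes from the Δ7 alkene (α-epoxidation, selenolate opening, selenoxide syn-elimination), and the alkene from sclareol 13-acetate by dehydration and alkene isomerisation.
5. Rings: no carbocycle is built; rings A and B with C5, C9, C10 and the side-chain C13 are bought in (−)-sclareol. The only rings formed are two transient oxiranes, the first to shift the alkene, the second to rebuild the C8 carbinol.

Assumption: labdane numbering is used; the SMILES is read as (13R)-6α-angeloyloxylabd-14-ene-8α,13-diol (5S,6S,8R,9R,10S,13R), and commercial (−)-sclareol has the matching C5, C8, C9, C10 and C13 configuration.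

**Route**

Step 1
Reactants: 1 (−)-sclareol
Product: 2 (13R)-8α-hydroxylabd-14-en-13-yl acetate (sclareol 13-acetate)
Conditions: Ac2O (1.2 equiv), Et3N, DMAP (0.2 equiv), CH2Cl2, 0 °C → rt
Reagents that add atoms: acetic anhydride, CC(=O)OC(C)=O
Why: DMAP-catalysed acetylation is sterically selective for the side-chain tertiary allylic C13–OH over the ring C8–OH (buried between C9 and the axial C17 methyl), which masks the ionisable vinyl carbinol and differentiates the two alcohols without touching a stereocentre.

Step 2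
Reactants: 2 (13R)-8α-hydroxylabd-14-en-13-yl acetate
Product: 4 (13R)-labda-8(17),14-dien-13-yl acetate (manool acetate), via 8-chlorosulfite 3 (not isolated)
Conditions: SOCl2, pyridine, CH2Cl2, −78 → 0 °C
Reagents that add atoms: none
Why: Dehydration through the chlorosulfite (E2 with pyridine) gives mainly the exocyclic alkene because the equatorial 8α leaving group has only C17–H bonds antiperiplanar, and any Δ7 isomer formed alongside is carried on because step 3 converges both on 5.

Step 3
Reactants: 4 (13R)-labda-8(17),14-dien-13-yl acetate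
Product: 5 (13R)-labda-7,14-dien-13-yl acetate
Conditions: Co(salen)Cl (3 mol %; salen = achiral N,N′-ethylenebis(3,5-di-tert-butylsalicylideneiminate)), PhSiH3 (6 mol %), benzene, rt
Reagents that add atoms: none
Why: Cobalt-hydride hydrogen-atom-transfer alkene isomerisation turns the 1,1-disubstituted alkene into the C8 tertiary radical, which loses the accessible C7–H to give the trisubstituted Δ7 alkene (the hindered C9–H is spared, so C9 is not epimerised), while the vinyl group on quaternary C13 has no allylic hydrogen and cannot move.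

Step 4
Reactants: 5 (13R)-labda-7,14-dien-13-yl acetate
Product: 6 (13R)-7α,8α-epoxylabd-14-en-13-yl acetate
Conditions: mCPBA (1.1 equiv), CH2Cl2, 0 °C
Reagents that add atoms: mCPBA, O=C(OO)c1cccc(Cl)c1
Why: Prilezhaev epoxidation takes the electron-rich trisubstituted ring alkene far faster than the vinyl group, and the peracid adds to the α face because the β face of C8 is screened by the axial C20 methyl, giving the 7α,8α-epoxide with C8–O α as in sclareol.

Step 5
Reactants: 6 (13R)-7α,8α-epoxylabd-14-en-13-yl acetate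
Product: 9 (13R)-8α-hydroxylabda-6,14-dien-13-yl acetate, via hydroxy selenide 7 (not isolated), via selenoxide 8 (not isolated)
Conditions: PhSeSePh, NaBH4, EtOH, reflux; then THF, 30% aq. H2O2, 0 °C → rt
Reagents that add atoms: none
Why: Sharpless–Lauer epoxide-to-allylic-alcohol transposition, in which PhSe⁻ opens the epoxide by SN2 with inversion at the secondary C7 (the tertiary C8 is blocked by C20) and the selenoxide syn-eliminates toward C6, the only side with a hydrogen, so the alkene moves to Δ6 and the 8α C–O bond is untouched.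

Step 6
Reactants: 9 (13R)-8α-hydroxylabda-6,14-dien-13-yl acetate
Product: 12 (13R)-6α-hydroxylabda-7,14-dien-13-yl acetate, via tertiary allyl perrhenate 10 (not isolated), via secondary allyl perrhenate 11 (not isolated)
Conditions: Ph3SiOReO3 (5 mol %), Et2O, −40 → 0 °C
Reagents that add atoms: none
Why: Key step, a rhenium-oxo-catalysed 1,3-transposition in which perrhenate ester 10 undergoes a suprafacial [3,3]-sigmatropic rearrangement on the α face, so the new C6–O bond forms on the face the C8–O bond leaves (6α, chirality transfer from C8), driven by the trisubstituted alkene and loss of the C17/C20 syn-diaxial methyl strain, while the acetate keeps the C13 carbinol out of the same reaction.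

Step 7
Reactants: 12 (13R)-6α-hydroxylabda-7,14-dien-13-yl acetate
Product: 13 (13R)-7α,8α-epoxy-6α-hydroxylabd-14-en-13-yl acetate
Conditions: mCPBA (1.1 equiv), CH2Cl2, 0 °C
Reagents that add atoms: mCPBA, O=C(OO)c1cccc(Cl)c1
Why: Hydroxyl-directed peracid epoxidation (Henbest), where hydrogen bonding to the 6α-OH and screening of the β face by C20 both send oxygen to the α face, rebuilding the C8–O bond in the 8α configuration while the vinyl group is left alone.

Step 8
Reactants: 13 (13R)-7α,8α-epoxy-6α-hydroxylabd-14-en-13-yl acetate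
Product: 14 (13R)-labd-14-ene-6α,8α,13-triol (6α-hydroxysclareol)
Conditions: LiAlH4 (excess), THF, 0 °C → reflux; aqueous work-up
Reagents that add atoms: none
Why: Hydride reduction in which LiAlH4 opens the trisubstituted epoxide by SN2 at the secondary C7, the only carbon open to backside attack, leaving the 8α tertiary alcohol with the β-methyl of sclareol, and the same reagent cleaves the C13 acetate so deprotection costs no extra step.

Step 9
Reactants: 14 (13R)-labd-14-ene-6α,8α,13-triol; 15 angelic acid
Product: 17 (13R)-8α,13-dihydroxylabd-14-en-6α-yl (Z)-2-methylbut-2-enoate (6α-angeloyloxysclareol; the target), via mixed anhydride 16 (not isolated)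
Conditions: 15, 2,4,6-Cl3C6H2COCl, Et3N, toluene, rt; then 14, toluene, 80 °C
Reagents that add atoms: none
Why: Yamaguchi esterification acylates only the secondary equatorial 6α-OH (both tertiary alcohols are inert), and the preformed mixed anhydride used without DMAP keeps the (Z)-2-methylbut-2-enoyl group from isomerising to the tiglate.

**Compound list**

1 | (−)-sclareol, (13R)-labd-14-ene-8α,13-diol | C=C[C@](C)(O)CC[C@@H]1[C@@]2(C)CCCC(C)(C)[C@@H]2CC[C@@]1(C)O | starting material
2 | (13R)-8α-hydroxylabd-14-en-13-yl acetate | C=C[C@](C)(OC(C)=O)CC[C@@H]1[C@@]2(C)CCCC(C)(C)[C@@H]2CC[C@@]1(C)O | intermediate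
3 | (13R)-13-acetoxylabd-14-en-8α-yl chlorosulfite | C=C[C@](C)(OC(C)=O)CC[C@@H]1[C@@]2(C)CCCC(C)(C)[C@@H]2CC[C@@]1(C)OS(=O)Cl | intermediate
4 | (13R)-labda-8(17),14-dien-13-yl acetate | C=C[C@](C)(OC(C)=O)CC[C@@H]1[C@@]2(C)CCCC(C)(C)[C@@H]2CCC1=C | intermediate
5 | (13R)-labda-7,14-dien-13-yl acetate | C=C[C@](C)(OC(C)=O)CC[C@@H]1[C@@]2(C)CCCC(C)(C)[C@@H]2CC=C1C | intermediate
6 | (13R)-7α,8α-epoxylabd-14-en-13-yl acetate | C=C[C@](C)(OC(C)=O)CC[C@@H]1[C@@]2(C)CCCC(C)(C)[C@@H]2C[C@H]3O[C@]31C | intermediate
7 | (13R)-8α-hydroxy-7β-(phenylselanyl)labd-14-en-13-yl acetate | C=C[C@](C)(OC(C)=O)CC[C@@H]1[C@@]2(C)CCCC(C)(C)[C@@H]2C[C@H]([Se]c3ccccc3)[C@@]1(C)O | intermediate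
8 | (13R)-8α-hydroxy-7β-(phenylseleninyl)labd-14-en-13-yl acetate | C=C[C@](C)(OC(C)=O)CC[C@@H]1[C@@]2(C)CCCC(C)(C)[C@@H]2C[C@H]([Se](=O)c3ccccc3)[C@@]1(C)O | intermediate
9 | (13R)-8α-hydroxylabda-6,14-dien-13-yl acetate | C=C[C@](C)(OC(C)=O)CC[C@@H]1[C@@]2(C)CCCC(C)(C)[C@@H]2C=C[C@@]1(C)O | intermediate
10 | (13R)-13-acetoxylabda-6,14-dien-8α-yl perrhenate | C=C[C@](C)(OC(C)=O)CC[C@@H]1[C@@]2(C)CCCC(C)(C)[C@@H]2C=C[C@@]1(C)O[Re](=O)(=O)=O | intermediate
11 | (13R)-13-acetoxylabda-7,14-dien-6α-yl perrhenate | C=C[C@](C)(OC(C)=O)CC[C@@H]1[C@@]2(C)CCCC(C)(C)[C@@H]2[C@@H](O[Re](=O)(=O)=O)C=C1C | intermediate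
12 | (13R)-6α-hydroxylabda-7,14-dien-13-yl acetate | C=C[C@](C)(OC(C)=O)CC[C@@H]1[C@@]2(C)CCCC(C)(C)[C@@H]2[C@@H](O)C=C1C | intermediate
13 | (13R)-7α,8α-epoxy-6α-hydroxylabd-14-en-13-yl acetate | C=C[C@](C)(OC(C)=O)CC[C@@H]1[C@@]2(C)CCCC(C)(C)[C@@H]2[C@@H](O)[C@H]3O[C@]31C | intermediate
14 | (13R)-labd-14-ene-6α,8α,13-triol | C=C[C@](C)(O)CC[C@@H]1[C@@]2(C)CCCC(C)(C)[C@@H]2[C@@H](O)C[C@@]1(C)O | intermediate
15 | angelic acid, (Z)-2-methylbut-2-enoic acid | C/C=C(/C)C(=O)O | starting material
16 | angelic 2,4,6-trichlorobenzoic anhydride | C/C=C(/C)C(=O)OC(=O)c1c(Cl)cc(Cl)cc1Cl | intermediate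
17 | (13R)-8α,13-dihydroxylabd-14-en-6α-yl (Z)-2-methylbut-2-enoate | C=C[C@](C)(O)CC[C@@H]1[C@@]2(C)CCCC(C)(C)[C@@H]2[C@@H](OC(=O)/C(C)=C\C)C[C@@]1(C)O | target

**Step count and risks**

Total step count: 9. Longest linear sequence: 9 steps from 1 (15 enters in the last step).

The three steps most likely to fail:

(a) Step 5. The selenolate has to open the 7α,8α-epoxide at C7 in the non-diaxial sense, because the diaxial mode would need attack at the tertiary C8; the opening may be slow or take another course. The fallback sets out from 5 and comes back at 9. Dihydroxylation of the ring alkene with OsO4 (cat.) and N-methylmorpholine N-oxide on the α face gives (13R)-7α,8α-dihydroxylabd-14-en-13-yl acetate F1. MsCl in pyridine sulfonylates only the secondary axial 7α-OH to give (13R)-8α-hydroxy-7α-(methanesulfonyloxy)labd-14-en-13-yl acetate F2. Its axial C7–O bond is antiperiplanar to H6β and C8 has no hydrogen, so E2 elimination with DBU in toluene at 100 °C gives 9 without any substitution at C7.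

(b) Step 6. The rhenium catalyst may ionise the substrate (dienes, loss or shift of the C13 acetate), or the pseudo-equatorial C8–O bond may rearrange poorly. The fallback sets out from 9 and comes back at 12. Oxidative transposition with C5H5NH[CrO3Cl] in CH2Cl2 (Babler–Dauben, the [3,3] shift of the chromate ester made irreversible by oxidation) gives (13R)-6-oxolabda-7,14-dien-13-yl acetate F3. Equilibrating Meerwein–Ponndorf–Verley reduction (Al(OiPr)3, iPrOH, toluene, 80 °C) then gives the pseudo-equatorial 6α-alcohol 12, since the 6β epimer is destabilised by the two syn-axial methyls C19 and C20.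

(c) Step 9. The 6α-OH is hindered by the C4 methyls, and forcing the acylation risks Z-to-E isomerisation to the tiglate. The fallback sets out from 14 and comes back at 17. Esterification of the 6α-OH with 2-[bis(2,2,2-trifluoroethoxy)phosphoryl]propanoic acid (N,N′-dicyclohexylcarbodiimide, DMAP, CH2Cl2) gives (13R)-8α,13-dihydroxylabd-14-en-6α-yl 2-[bis(2,2,2-trifluoroethoxy)phosphoryl]propanoate F4. Still–Gennari olefination (KN(SiMe3)2, 18-crown-6, THF, −78 °C, then acetaldehyde) builds the (Z)-2-methylbut-2-enoate on the molecule and gives 17.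

**Further compounds**

F1 | step 5 | (13R)-7α,8α-dihydroxylabd-14-en-13-yl acetate | C=C[C@](C)(OC(C)=O)CC[C@@H]1[C@@]2(C)CCCC(C)(C)[C@@H]2C[C@@H](O)[C@@]1(C)O
F2 | step 5 | (13R)-8α-hydroxy-7α-(methanesulfonyloxy)labd-14-en-13-yl acetate | C=C[C@](C)(OC(C)=O)CC[C@@H]1[C@@]2(C)CCCC(C)(C)[C@@H]2C[C@@H](OS(C)(=O)=O)[C@@]1(C)O
F3 | step 6 | (13R)-6-oxolabda-7,14-dien-13-yl acetate | C=C[C@](C)(OC(C)=O)CC[C@@H]1[C@@]2(C)CCCC(C)(C)[C@@H]2C(=O)C=C1C
F4 | step 9 | (13R)-8α,13-dihydroxylabd-14-en-6α-yl 2-[bis(2,2,2-trifluoroethoxy)phosphoryl]propanoate | C=C[C@](C)(O)CC[C@@H]1[C@@]2(C)CCCC(C)(C)[C@@H]2[C@@H](OC(=O)C(C)P(=O)(OCC(F)(F)F)OCC(F)(F)F)C[C@@]1(C)O
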